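**Retrosynthetic overview**
- Feature: in ring C, C4 is an isolated carbonyl carbon bonded only to C4a of ring A and to C3. C3 bears ring B and the one-carbon unit C2, which is the aryl/methyl pattern of the ketone carbon of 2,3,4-trimethoxyacetophenone.
- Disconnections, in retrosynthetic order: C2=C3 (dehydrogenation of an isoflavanone), O1–C2 (oxa-Michael addition of the C8a phenol to a 2-aryl enone), then C4a–C4 and C3–C4 together in one palladium-catalysed three-component coupling.
- In that coupling C4 comes from CO, C3 and C2 from the acetophenone tosylhydrazone (as a carbene), and ring A from an ortho-iodo, MOM-protected phenol.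
- Ring order: rings A and B are bought as arenes; ring C is closed in step 5 (O1–C2) and turned into the 4-pyranone in step 6.

Key step: step 4

Remark on the chemistry: the target has no stereocentre. Isoflavanone 11 is carried as the racemate, and hydrazone 6 is drawn as the E isomer although its geometry is lost once it becomes diazoalkane 8.

**Step 1**
Reactants: 1 3,4-dimethoxyphenol
Product: 2 2-iodo-4,5-dimethoxyphenol
Conditions: NIS (1.05 equiv), TFA (10 mol%), MeCN, 0 °C to rt, dark
Reagents that add atoms: N-iodosuccinimide, O=C1CCC(=O)N1I
Why: Electrophilic aromatic iodination of a phenol whose para position is blocked by methoxy; iodine should enter the ortho carbon that is also para to the 3-methoxy group, not the hindered carbon between OH and OMe.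

**Step 2**
Reactants: 2 2-iodo-4,5-dimethoxyphenol
Product: 3 1-iodo-4,5-dimethoxy-2-(methoxymethoxy)benzene
Conditions: MOMCl (1.5 equiv), iPr2NEt (2 equiv), CH2Cl2, 0 °C to rt
Reagents that add atoms: chloromethyl methyl ether, COCCl
Why: O-alkylation of the phenol to its methoxymethyl acetal under amine base; the acetal is inert to carbonate, CO and zerovalent palladium and stops the phenoxide from trapping the aroylpalladium as an aryl ester.

**Step 3**
Reactants: 4 2,3,4-trimethoxyacetophenone; 5 4-methylbenzenesulfonohydrazide
Product: 6 N'-[(E)-1-(2,3,4-trimethoxyphenyl)ethylidene]-4-methylbenzenesulfonohydrazide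
Conditions: MeOH, AcOH (cat.), 60 °C, then cool and crystallise
Reagents that add atoms: none
Why: Acid-catalysed condensation of a ketone with a sulfonyl hydrazide gives the N-tosylhydrazone, which should crystallise as the E isomer with the sulfonamide nitrogen anti to the aryl group.

**Step 4**
Reactants: 3 1-iodo-4,5-dimethoxy-2-(methoxymethoxy)benzene; 6 N'-[(E)-1-(2,3,4-trimethoxyphenyl)ethylidene]-4-methylbenzenesulfonohydrazide (1.3 equiv); 7 carbon monoxide
Product: 9 1-[4,5-dimethoxy-2-(methoxymethoxy)phenyl]-2-(2,3,4-trimethoxyphenyl)prop-2-en-1-one, via diazoalkane 8 (not isolated)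
Conditions: Pd(PPh3)4 (5 mol%), K2CO3 (3 equiv), CO (1 atm, balloon), 1,4-dioxane, 80 °C
Reagents that add atoms: none
Why: Zerovalent palladium adds oxidatively into the C–I bond of 3 and CO inserts to give the aroylpalladium iodide, which forms C4a–C4. Carbonate converts 6 into diazoalkane 8 (Bamford–Stevens), which loses N2 on palladium to give an aroylpalladium carbene; 1,2-shift of the acyl group to the carbene carbon forms C3–C4, and beta-hydride elimination from the former acetyl methyl group, the only carbon with beta-hydrogens, gives the 1,1-disubstituted enone and a palladium hydride that the base returns to the zerovalent state. The closest known reaction type is the palladium-catalysed carbonylation of aryl iodides with acyl migratory insertion into carbenes from N-tosylhydrazones of aryl methyl ketones, which gives 2-aryl enones. No ring is closed and no stereocentre is created. The selectivity needed is CO insertion before carbene uptake, since the reverse order gives the carbonyl-free 1,1-diarylethene; the electron-rich, ortho-substituted aryl group should migrate to CO quickly, CO is kept in excess, and the sparingly soluble carbonate releases 8 only slowly.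

**Step 5**
Reactants: 9 1-[4,5-dimethoxy-2-(methoxymethoxy)phenyl]-2-(2,3,4-trimethoxyphenyl)prop-2-en-1-one
Product: 11 6,7-dimethoxy-3-(2,3,4-trimethoxyphenyl)chroman-4-one (racemic isoflavanone), via phenolic enone 10 (not isolated)
Conditions: TsOH·H2O (20 mol%), MeOH, 60 °C; then Et3N (0.5 equiv), rt
Reagents that add atoms: none
Why: Acid-catalysed transacetalisation to methanol removes the MOM group, and the freed phenol adds to the terminal CH2 of the enone in a 6-endo-trig oxa-Michael closure of ring C (O1–C2), finished by the amine; C3 forms without control, so 11 is racemic, which does not matter because step 6 removes this centre.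

**Step 6**
Reactants: 11 6,7-dimethoxy-3-(2,3,4-trimethoxyphenyl)chroman-4-one
Product: 12 6,7,2',3',4'-pentamethoxyisoflavone, i.e. 6,7-dimethoxy-3-(2,3,4-trimethoxyphenyl)-4H-chromen-4-one
Conditions: DDQ (1.5 equiv), 1,4-dioxane, 100 °C
Reagents that add atoms: none
Why: Quinone dehydrogenation of an isoflavanone (hydride abstraction from C2 of the enol, then proton loss) gives the aromatic chromen-4-one; the aryl methyl ethers should not be touched.

**Compound list**
1 | 3,4-dimethoxyphenol | COc1ccc(O)cc1OC | starting material
2 | 2-iodo-4,5-dimethoxyphenol | COc1cc(O)c(I)cc1OC | intermediate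
3 | 1-iodo-4,5-dimethoxy-2-(methoxymethoxy)benzene | COCOc1cc(OC)c(OC)cc1I | intermediate
4 | 2,3,4-trimethoxyacetophenone | CC(=O)c1ccc(OC)c(OC)c1OC | starting material
5 | 4-methylbenzenesulfonohydrazide | Cc1ccc(cc1)S(=O)(=O)NN | starting material
6 | N'-[(E)-1-(2,3,4-trimethoxyphenyl)ethylidene]-4-methylbenzenesulfonohydrazide | C/C(c1ccc(OC)c(OC)c1OC)=N\NS(=O)(=O)c1ccc(C)cc1 | intermediate
7 | carbon monoxide | [C-]#[O+] | starting material
8 | 1-(1-diazoethyl)-2,3,4-trimethoxybenzene | CC(=[N+]=[N-])c1ccc(OC)c(OC)c1OC | intermediate (not isolated)
9 | 1-[4,5-dimethoxy-2-(methoxymethoxy)phenyl]-2-(2,3,4-trimethoxyphenyl)prop-2-en-1-one | COCOc1cc(OC)c(OC)cc1C(=O)C(=C)c1ccc(OC)c(OC)c1OC | intermediate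
10 | 1-(2-hydroxy-4,5-dimethoxyphenyl)-2-(2,3,4-trimethoxyphenyl)prop-2-en-1-one | COc1cc(O)c(cc1OC)C(=O)C(=C)c1ccc(OC)c(OC)c1OC | intermediate (not isolated)
11 | 6,7-dimethoxy-3-(2,3,4-trimethoxyphenyl)chroman-4-one, racemic at C3 | COc1cc2OCC(c3ccc(OC)c(OC)c3OC)C(=O)c2cc1OC | intermediate
12 | 6,7,2',3',4'-pentamethoxyisoflavone | COc1cc2occ(-c3ccc(OC)c(OC)c3OC)c(=O)c2cc1OC | target

**Step count**
Total: 6 steps. Longest linear sequence: 5 steps (steps 1, 2, 4, 5, 6 from 3,4-dimethoxyphenol); step 3 is a one-step branch.

**Steps most likely to fail**

Step 4. Three processes could erode it. The arylpalladium may take up the carbene before CO inserts, which gives the carbonyl-free coupling. The diazoalkane may decompose thermally to styrene or azine. The 1,1-disubstituted enone may dimerise or oligomerise under the hot basic conditions, so 9 should be filtered quickly and taken straight into step 5.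
The fallback sets out from phenol 1 and builds C4a–C4 by acylation instead. Friedel–Crafts C-acylation of 1 with commercial 2,3,4-trimethoxyphenylacetic acid (OC(=O)Cc1ccc(OC)c(OC)c1OC) in BF3·OEt2 at 85 °C should occur at the same carbon that is iodinated in step 1. It should give the deoxybenzoin 1-(2-hydroxy-4,5-dimethoxyphenyl)-2-(2,3,4-trimethoxyphenyl)ethanone F1. Heating F1 with N,N-dimethylformamide dimethyl acetal in toluene at 100 °C should give the enaminone 3-(dimethylamino)-1-(2-hydroxy-4,5-dimethoxyphenyl)-2-(2,3,4-trimethoxyphenyl)prop-2-en-1-one F2 (enamine geometry not defined and lost on ring closure). The phenol of F2 then adds and dimethylamine is expelled, and the fallback comes back to the route at 12.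

Step 5. Once the acetal is gone, the free enone may be lost to oligomerisation, hetero-Diels–Alder dimerisation or lasting addition of methanol before the phenol closes the ring; acetal cleavage may also stall.
The fallback sets out from 9 and masks the enone first. Conjugate addition of dimethylamine (2 M in THF, rt) should give the Mannich base 3-(dimethylamino)-1-[4,5-dimethoxy-2-(methoxymethoxy)phenyl]-2-(2,3,4-trimethoxyphenyl)propan-1-one F3 (racemic), which can be purified by acid–base extraction. Methanolic HCl at 40 °C should then remove the acetal to give 3-(dimethylamino)-1-(2-hydroxy-4,5-dimethoxyphenyl)-2-(2,3,4-trimethoxyphenyl)propan-1-one F4 (racemic, handled as its hydrochloride). Warming F4 with NaOAc in EtOH should eliminate dimethylamine, so that enone 10 appears only at low concentration beside the phenoxide and closes to the isoflavanone. The fallback comes back at 11.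

Step 6. The dehydrogenation may stall through slow enolisation or charge-transfer complexation, or the oxidant may attack the electron-rich rings.
The fallback sets out from 11. Soft enolisation with TMSOTf and Et3N in CH2Cl2 at 0 °C should give the silyl enol ether [6,7-dimethoxy-3-(2,3,4-trimethoxyphenyl)-2H-chromen-4-yl]oxy(trimethyl)silane F5. Saegusa–Ito oxidation with Pd(OAc)2 (1.1 equiv) in MeCN at rt to 40 °C should follow: the silyl group is transferred to acetate, a divalent palladium enolate forms, and beta-hydride elimination of a C2 hydrogen gives the chromen-4-one. The fallback comes back at 12.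

**Further compounds**
F1 | step 4 | 1-(2-hydroxy-4,5-dimethoxyphenyl)-2-(2,3,4-trimethoxyphenyl)ethanone | COc1cc(O)c(cc1OC)C(=O)Cc1ccc(OC)c(OC)c1OC
F2 | step 4 | 3-(dimethylamino)-1-(2-hydroxy-4,5-dimethoxyphenyl)-2-(2,3,4-trimethoxyphenyl)prop-2-en-1-one (double-bond geometry not defined) | CN(C)C=C(C(=O)c1cc(OC)c(OC)cc1O)c1ccc(OC)c(OC)c1OC
F3 | step 5 | 3-(dimethylamino)-1-[4,5-dimethoxy-2-(methoxymethoxy)phenyl]-2-(2,3,4-trimethoxyphenyl)propan-1-one (racemic) | CN(C)CC(C(=O)c1cc(OC)c(OC)cc1OCOC)c1ccc(OC)c(OC)c1OC
F4 | step 5 | 3-(dimethylamino)-1-(2-hydroxy-4,5-dimethoxyphenyl)-2-(2,3,4-trimethoxyphenyl)propan-1-one (racemic) | CN(C)CC(C(=O)c1cc(OC)c(OC)cc1O)c1ccc(OC)c(OC)c1OC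
F5 | step 6 | [6,7-dimethoxy-3-(2,3,4-trimethoxyphenyl)-2H-chromen-4-yl]oxy(trimethyl)silane | COc1cc2OCC(c3ccc(OC)c(OC)c3OC)=C(O[Si](C)(C)C)c2cc1OC
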